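Numbering used throughout: 1 2,4-dihydroxyacetophenone; 2 its diacetate; 3 the α-acetoxy triacetate; 4 3,7-diacetoxy-2-methylchromone; 5 the 2-carbaldehyde; 6 Ohira–Bestmann reagent; 7 the 2-ethynylchromone diacetate; 8 2,3-dimethoxybuta-1,3-diene; 9 the cyclohexa-1,4-diene cycloadduct; 10 the flavonol diacetate; 11 3,7-dihydroxy-3',4'-dimethoxyflavone; 12 prenyl bromide; 13 the target.

## Analysis of the target

Target 13 is a flavonol: benzo ring A is fused to 4-pyranone ring C (a 4H-chromen-4-one), C2 carries the 3,4-dimethoxyphenyl ring B, C3 a free enolic hydroxyl and O7 a 3-methylbut-2-enyl (prenyl) ether. It has no stereocentre and no alkene geometry to set, because the prenyl double bond ends in two methyl groups. The problem is therefore one of constitution and chemoselectivity only.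

The most fragile group is the aryl prenyl ether. It ionises under acid, rearranges sigmatropically on strong heating, is attacked at its allylic positions by selenium- and quinone-based oxidants, and does not survive hydrogenation. The 3-hydroxy-4-pyranone is acidic and chelating, and as its anion it is an electron-rich enolate. C2 of the chromone is open to hard nucleophiles.

The difficulty is that four oxygens are present in three different states (two methyl ethers, one prenyl ether, one free hydroxyl), so no late selective dealkylation can be afforded, and that in this plan ring B is built rather than bought. The plan rests on one feature of ring B. C3' and C4' both carry methoxy groups and are flanked by the unsubstituted C2' and C5'; these four carbons with their two oxygens are the skeleton of a 2,3-dimethoxybutadiene. The remaining pair C1'–C6' is then a two-carbon unit bound through C1' to C2, that is, an ethynyl group. That alkyne is conjugated through C2=C3 with C4=O, which is what makes it a dienophile.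

## Retrosynthetic reasoning

13 ⇒ 11 + 12. The O7–CH2 bond of the allylic ether is cut first, so it is made last. The prenyl group is the one part of 13 that would not tolerate the upstream chemistry: allylic C–H oxidation at the C2 methyl group, a cycloaddition that may need prolonged heating, and a quinone-mediated dehydrogenation. The forward step must alkylate O7 and leave O3 alone. In 11 the 7-hydroxyl is a vinylogous carboxylic acid (para to the C4 acyl carbon), while the 3-hydroxyl is a weaker acid held in a hydrogen bond to C4=O, so one equivalent of weak base should select O7.

11 ⇒ 10. Both hydroxyls are traced back to acetates. Acyl groups are preferred to ethers because they hold back the lone pairs on O3 and O7 from the dienophile of the key step, and because they leave by mild transesterification that cannot touch the two methyl ethers.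

10 ⇒ 9. Ring B is taken back to a cyclohexa-1,4-diene by adding hydrogen at C2' and C5'. The forward step is a dehydrogenation driven by aromatisation of a ring that already holds two enol ethers, so one equivalent of a quinone oxidant at room temperature should suffice.

9 ⇒ 7 + 8. The ring bonds C1'–C2' and C5'–C6' are cut together. This is the only pair of cuts in ring B that gives a symmetric four-carbon partner, 8, so the forward cycloaddition has no regiochemical question; any other pair would call for an unsymmetrical diene. The gain is large: the aryl ring shrinks to a two-carbon alkyne on the heterocycle. The forward reaction must be a normal-demand [4+2] addition to the alkyne and must spare the C2=C3 bond. In 7 the substituent on O7 is acetyl rather than prenyl. This spectator change widens the thermal window of the cycloaddition and removes the only group that the later dehydrogenation could damage.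

7 ⇒ 5 + 6. The terminal alkyne carbon (the future C6') is removed to leave aldehyde 5; in the forward sense it is supplied by the diazo carbon of 6. The homologation must keep the acyl group on O3. A free 3-oxide next to the formyl group is the enolate of a 1,3-dicarbonyl system and would no longer accept a nucleophile. The anion of the reagent is therefore preformed and used at low temperature instead of the usual carbonate-in-alcohol protocol.

5 ⇒ 4. The formyl group is traced back to a methyl group. This is a C–H oxidation at the one position that C4=O activates vinylogously, and it lets the C2 carbon arrive with ring construction.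

4 ⇒ 3. Ring C is opened at O1–C2 and C2–C3. C2 and its methyl group are an acetyl unit delivered to the α-carbon of the aryl ketone, and O1 is the ortho phenol oxygen. The forward step is a one-pot C-acetylation and cyclodehydration. Because the α-carbon already carries an acetoxy group, the C3 oxygen is in place and the heterocycle never has to be oxidised.

3 ⇒ 2 ⇒ 1. The C–O bond at the ketone α-carbon is cut, then the two aryl acetates. The α-oxidation must be run on 2, not on 1, because an electrophilic oxidant would attack the free resorcinol-type phenols of 1 instead of the enol.

## Alternatives that were turned down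

Alternative 1: Ring A is taken as an aryne and the bonds O1–C8a, C4–C4a and O1–C2 are made in one operation. Fluoride would release a 3-chloroaryne from the silyl triflate A3. The carboxylate of the arylpropiolic acid A2 would add at the aryne carbon remote from chlorine, the acyl group would shift to the adjacent carbanion, and the phenoxide would close ring C by 6-endo addition to the ynone, giving the flavone A1. In its favour, it is convergent, three bonds form in one flask, ring B arrives complete from A2, and the chlorine makes the aryne addition regioselective. Against it, A1 is far from 13: the C5 chlorine is a pure auxiliary and must be removed, C3 still carries hydrogen and must be oxygenated late on an electron-rich flavone, and the benzyl ether must be exchanged for prenyl. A3 itself needs a multi-step synthesis, and without the chlorine the aryne would not be regioselective. Alternative 1 is stronger on convergence. The chosen route instead carries the C3 oxygen from its second step, needs no auxiliary atom, and has a two-step end-game after aromatisation.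

Alternative 2: Ring C is made by ring expansion of a five-membered ring, forming O1–C2 and the C3–O bond. The aurone A5 would be dibrominated to A6, and alkali in alcohol would open the coumaranone and reclose the phenoxide on the benzylic carbon to give A4, which is the same compound as 11. On step economy this alternative is clearly stronger: A5 is one condensation away from purchasable material, so A4 would be reached in about three steps against eight for 11 here. Against it, the halogenation of A5 must compete with electrophilic substitution on two electron-rich rings (the free-phenol ring A and the veratrole ring B). In addition, with a donor-substituted ring B the benzylic bromide of A6 ionises easily, so elimination back to A5 or formation of non-hydroxylated by-products can rival the expansion. The chosen route keeps electrophilic halogen away from the electron-rich rings and fixes the ring B pattern through the symmetry of 8. It is also modular: alkyne 7 could give other ring B patterns simply by changing the diene.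

Alternative 3: The C3–C4 bond is cut with reversed polarity. A triazolium-derived carbene would convert the aromatic aldehyde of dialdehyde A8 into an acyl-anion equivalent, which adds to the aliphatic aldehyde and closes ring C as the trans dihydroflavonol A7 (racemic). In its favour, it is mild and metal-free, the prenyl ether is in place from the start, and the C3 oxygen appears directly. On gentleness to the prenyl group it is as good as or better than the chosen route. Against it, A8 contains an α-aryl-α-aryloxy acetaldehyde that enolises, autoxidises and eliminates readily. The carbene also adds more easily to the aliphatic than to the aromatic aldehyde, so the regioisomeric acyloin or a mixture through the shared enediol is likely. The two stereocentres of A7 are made only to be destroyed in an extra dehydrogenation, which again must spare the prenyl ether. The chosen route uses only stable, achiral intermediates and concentrates its risk in one pericyclic step.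

Key step: step 6

Remark: compounds 1, 6, 8 and 12 are taken as purchasable; every chiral intermediate of a fallback is racemic.

## Route

Step 1
Reactants: 1 2,4-dihydroxyacetophenone
Product: 2 4-acetyl-1,3-phenylene diacetate
Conditions: Ac2O, pyridine, DMAP (cat.), CH2Cl2, 0 °C → rt
Reagents that add atoms: acetic anhydride, CC(=O)OC(C)=O
Why: Nucleophilic-catalysed O-acylation of both phenols; DMAP is needed for the hydrogen-bonded ortho hydroxyl. Masking the phenols prevents their oxidation in step 2.

Step 2
Reactants: 2 4-acetyl-1,3-phenylene diacetate
Product: 3 2-[2,4-bis(acetyloxy)phenyl]-2-oxoethyl acetate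
Conditions: PhI(OAc)2, BF3·OEt2, AcOH, rt
Reagents that add atoms: (diacetoxyiodo)benzene, CC(=O)OI(OC(C)=O)c1ccccc1
Why: α-Acetoxylation of a ketone with a trivalent iodine reagent: the BF3-promoted enol attacks iodine, and acetate displaces iodobenzene from the α-carbon. The methyl group is the only enolisable position, and the aryl acetates are too electron-poor to be oxidised.

Step 3
Reactants: 3 2-[2,4-bis(acetyloxy)phenyl]-2-oxoethyl acetate
Product: 4 2-methyl-4-oxo-4H-chromene-3,7-diyl diacetate
Conditions: Ac2O, NaOAc, 160–170 °C
Reagents that add atoms: acetic anhydride, CC(=O)OC(C)=O
Why: Kostanecki–Robinson reaction: the α-carbon, acidified by the ketone and the acetoxy group, is C-acetylated, the ortho phenol oxygen closes on the new acetyl carbonyl, and dehydration gives the 2-methylchromone. With only one α-hydrogen left after acylation no 3-acetyl product can form, and the hot anhydride keeps O7 and O3 acetylated.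

Step 4
Reactants: 4 2-methyl-4-oxo-4H-chromene-3,7-diyl diacetate
Product: 5 2-formyl-4-oxo-4H-chromene-3,7-diyl diacetate
Conditions: SeO2, 1,4-dioxane (dry), reflux
Reagents that add atoms: selenium dioxide, O=[Se]=O
Why: Riley oxidation: the C2 methyl group is vinylogously α to C4=O and enolises towards tetravalent selenium, as in the known oxidation of 2-methylchromones to chromone-2-carbaldehydes. The oxidation stops at the aldehyde, and the acetates are inert in the dry neutral medium.

Step 5
Reactants: 5 2-formyl-4-oxo-4H-chromene-3,7-diyl diacetate; 6 dimethyl (1-diazo-2-oxopropyl)phosphonate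
Product: 7 2-ethynyl-4-oxo-4H-chromene-3,7-diyl diacetate
Conditions: 6 (1.3 equiv), NaOMe (1.25 equiv), THF, −78 °C; then 5, −78 → 0 °C; AcOH quench
Reagents that add atoms: none
Why: Seyferth–Gilbert homologation with the preformed anion of the deacetylated reagent: addition to the very electrophilic aldehyde, loss of dimethyl phosphate and of N2, and 1,2-hydrogen shift of the alkylidene carbene give the alkyne, whose new carbon is the diazo carbon of 6. Because the alkoxide is used up in cleaving 6 before 5 is added and the addition is fast at low temperature, the acetate on O3 should stay in place and keep the aldehyde reactive.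

Step 6
Reactants: 7 2-ethynyl-4-oxo-4H-chromene-3,7-diyl diacetate; 8 2,3-dimethoxybuta-1,3-diene
Product: 9 2-(4,5-dimethoxycyclohexa-1,4-dien-1-yl)-4-oxo-4H-chromene-3,7-diyl diacetate
Conditions: 8 (4 equiv), BHT (cat.), toluene, sealed tube (base-washed), 130 °C
Reagents that add atoms: none
Why: The step is a concerted, suprafacial [4+2] cycloaddition of normal electron demand (Diels–Alder reaction): the HOMO of 8, raised by its two methoxy groups, overlaps with the LUMO of the alkyne of 7, which is lowered because the triple bond is conjugated through C2=C3 with C4=O (a vinylogous ynone) and because O3 and O7 carry acyl groups that hold back their lone pairs. The closest known reaction type is the thermal addition of 2,3-dialkoxybutadienes to conjugated acetylenes such as propiolates and ethynyl ketones, which gives 4,5-dialkoxycyclohexa-1,4-dienes that are dehydrogenated to veratroles. Ring B is closed in one intermolecular event: s-cis 8 and the alkyne meet in a boat-like six-membered transition state and both σ bonds, C1'–C2' and C5'–C6', form together, leaving the C1'=C6' and C3'=C4' double bonds. No stereocentre is created, since the two new sp3 carbons are CH2 groups, so there is nothing to control and no endo/exo question. Regioselectivity is not an issue because 8 is symmetric and either orientation gives the same 9. Chemoselectivity for the terminal alkyne over the C2=C3 bond is secured because that bond is tetrasubstituted and part of the vinylogous ester of ring C, while the alkyne is sterically open; 9 is a non-conjugated diene and cannot add a second molecule of 8. The excess of 8, the radical inhibitor and acid-free glass are there to outrun oligomerisation and hydrolysis of the enol-ether diene, and the absence of any allyl aryl ether in 7 allows the temperature to be raised if the addition is slow.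

Step 7
Reactants: 9 2-(4,5-dimethoxycyclohexa-1,4-dien-1-yl)-4-oxo-4H-chromene-3,7-diyl diacetate
Product: 10 2-(3,4-dimethoxyphenyl)-4-oxo-4H-chromene-3,7-diyl diacetate
Conditions: DDQ (1.1 equiv), toluene, 0 °C → rt
Reagents that add atoms: none
Why: Quinone dehydrogenation: hydride abstraction from a ring CH2 that is allylic to both double bonds gives a cation stabilised by a methoxy group, and proton loss aromatises ring B. The gain of aromaticity makes this far faster than any attack on the acetates or the chromone.

Step 8
Reactants: 10 2-(3,4-dimethoxyphenyl)-4-oxo-4H-chromene-3,7-diyl diacetate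
Product: 11 2-(3,4-dimethoxyphenyl)-3,7-dihydroxy-4H-chromen-4-one
Conditions: K2CO3 (cat.), MeOH–THF, rt; AcOH quench
Reagents that add atoms: none
Why: Base-catalysed transesterification of one aryl and one enol acetate, both activated by their good leaving groups. The methyl ethers and the flavonol nucleus are inert to carbonate in methanol at room temperature.

Step 9
Reactants: 11 2-(3,4-dimethoxyphenyl)-3,7-dihydroxy-4H-chromen-4-one; 12 1-bromo-3-methylbut-2-ene (prenyl bromide)
Product: 13 2-(3,4-dimethoxyphenyl)-3-hydroxy-7-[(3-methylbut-2-en-1-yl)oxy]-4H-chromen-4-one
Conditions: K2CO3 (1.05 equiv), 12 (1.05 equiv), acetone, 40 °C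
Reagents that add atoms: none
Why: Williamson ether synthesis by SN2 attack at the primary allylic carbon of 12. With one equivalent of weak base only the more acidic 7-hydroxyl (para to the C4 acyl carbon) is ionised, while the 3-hydroxyl stays protonated and hydrogen-bonded to C4=O, so O7 should be alkylated selectively.

## Compound list

1 | 1-(2,4-dihydroxyphenyl)ethan-1-one (2,4-dihydroxyacetophenone) | CC(=O)c1ccc(O)cc1O | starting material
2 | 4-acetyl-1,3-phenylene diacetate | CC(=O)Oc1ccc(C(C)=O)c(OC(C)=O)c1 | intermediate
3 | 2-[2,4-bis(acetyloxy)phenyl]-2-oxoethyl acetate | CC(=O)OCC(=O)c1ccc(OC(C)=O)cc1OC(C)=O | intermediate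
4 | 2-methyl-4-oxo-4H-chromene-3,7-diyl diacetate | Cc1oc2cc(OC(C)=O)ccc2c(=O)c1OC(C)=O | intermediate
5 | 2-formyl-4-oxo-4H-chromene-3,7-diyl diacetate | O=Cc1oc2cc(OC(C)=O)ccc2c(=O)c1OC(C)=O | intermediate
6 | dimethyl (1-diazo-2-oxopropyl)phosphonate | COP(=O)(OC)C(=[N+]=[N-])C(C)=O | starting material
7 | 2-ethynyl-4-oxo-4H-chromene-3,7-diyl diacetate | C#Cc1oc2cc(OC(C)=O)ccc2c(=O)c1OC(C)=O | intermediate
8 | 2,3-dimethoxybuta-1,3-diene | C=C(OC)C(=C)OC | starting material
9 | 2-(4,5-dimethoxycyclohexa-1,4-dien-1-yl)-4-oxo-4H-chromene-3,7-diyl diacetate | COC1=C(OC)CC(c2oc3cc(OC(C)=O)ccc3c(=O)c2OC(C)=O)=CC1 | intermediate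
10 | 2-(3,4-dimethoxyphenyl)-4-oxo-4H-chromene-3,7-diyl diacetate | COc1ccc(-c2oc3cc(OC(C)=O)ccc3c(=O)c2OC(C)=O)cc1OC | intermediate
11 | 2-(3,4-dimethoxyphenyl)-3,7-dihydroxy-4H-chromen-4-one | COc1ccc(-c2oc3cc(O)ccc3c(=O)c2O)cc1OC | intermediate
12 | 1-bromo-3-methylbut-2-ene (prenyl bromide) | CC(C)=CCBr | starting material
13 | 2-(3,4-dimethoxyphenyl)-3-hydroxy-7-[(3-methylbut-2-en-1-yl)oxy]-4H-chromen-4-one | COc1ccc(-c2oc3cc(OCC=C(C)C)ccc3c(=O)c2O)cc1OC | target

Total step count: 9. Longest linear sequence: 9 steps (1 → 13).

## Steps least certain to work

Step 6 (key step). The alkyne is activated only vinylogously, so the cycloaddition may be slower than oligomerisation or hydrolysis of the enol-ether diene at the temperature it needs, and conversion may stall. The fallback replaces the alkyne by a nitroalkene as its synthetic equivalent; it sets out from 5 and comes back to the route at 9. Aldehyde 5 would be condensed with nitromethane (NH4OAc, AcOH, 80 °C; Henry condensation with dehydration) to (E)-2-(2-nitroethenyl)-4-oxo-4H-chromene-3,7-diyl diacetate F1. As a much stronger dienophile, F1 should add 8 in toluene at 80–100 °C with retention of the alkene geometry, giving racemic trans-2-(3,4-dimethoxy-6-nitrocyclohex-3-en-1-yl)-4-oxo-4H-chromene-3,7-diyl diacetate F2. DBU in THF should then remove nitrous acid by an E1cB process that begins at the ring C–H next to the chromone (vinylogously α to C4=O), placing the new double bond at C1'=C6' and giving 9. Any double-bond isomer would converge at 10 in step 7.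

Step 5. The acetyl group on O3 may be transferred to the phosphonate anion or to residual alkoxide before the aldehyde is consumed; the resulting 3-oxide is the enolate of a 1,3-dicarbonyl system and shuts down the addition. Conjugate addition of alkoxide to the activated alkyne is a second risk. The fallback exchanges the esters for base-stable ethers so that the standard protocol can be used; it sets out from 5 and comes back at 7. Transesterification (K2CO3 cat., MeOH) would give 3,7-dihydroxy-4-oxo-4H-chromene-2-carbaldehyde F3, and MOMCl with iPr2NEt in CH2Cl2 would give 3,7-bis(methoxymethoxy)-4-oxo-4H-chromene-2-carbaldehyde F4. Homologation with 6 under K2CO3 in MeOH at 0 °C → rt should give 2-ethynyl-3,7-bis(methoxymethoxy)-4H-chromen-4-one F5. TFA in wet CH2Cl2 at 0 °C would release 2-ethynyl-3,7-dihydroxy-4H-chromen-4-one F6, and Ac2O with pyridine would return 7.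

Step 3. At 160–170 °C the ring may close the wrong way: through the methyl group of the ortho O-acetyl onto the ketone (Perkin-type closure to a coumarin), or by phenoxide displacement of the α-acetate to a five-membered benzofuranone. Acyl scrambling and charring are further risks. The fallback makes the same two bonds stepwise under kinetic control; it sets out from 3 and comes back at 4. LiN(SiMe3)2 (2.2 equiv) in THF at −78 → 0 °C should deprotonate the most acidic α-carbon and move the ortho acetyl group from oxygen to carbon (Baker–Venkataraman rearrangement), giving 4-[2-(acetyloxy)-3-oxobutanoyl]-3-hydroxyphenyl acetate F7. AcOH with H2SO4 (cat.) at 60 °C should then cyclodehydrate F7 to 4.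

Step 9. Site selectivity may erode: once the 7-phenoxide is consumed, proton exchange can expose the 3-oxide to a second alkylation. The fallback differentiates the two oxygens by selective deacylation instead of selective alkylation; it sets out from 10 and comes back at 13. PhSH and imidazole in N-methylpyrrolidone at 0 °C → rt should thiolyse only the 7-acetate, which has the better leaving phenoxide, giving 2-(3,4-dimethoxyphenyl)-7-hydroxy-4-oxo-4H-chromen-3-yl acetate F8. Alkylation with 12 (K2CO3, acetone) would give 2-(3,4-dimethoxyphenyl)-7-[(3-methylbut-2-en-1-yl)oxy]-4-oxo-4H-chromen-3-yl acetate F9, and K2CO3 (cat.) in MeOH would remove the last acetate to give 13.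

Step 2. A second acetoxylation at the same carbon, slow enolisation of the deactivated ketone, or participation of the ortho ester oxygen with closure to a benzofuranone may lower the efficiency. The fallback goes through a halide and a substitution; it sets out from 2 and comes back at 3. CuBr2 in EtOAc–CHCl3 at reflux should give 4-(bromoacetyl)-1,3-phenylene diacetate F10, and KOAc in DMF at rt should displace bromide to give 3.

## Further compounds

F1 | step 6 | (E)-2-(2-nitroethenyl)-4-oxo-4H-chromene-3,7-diyl diacetate | O=[N+]([O-])/C=C/c1oc2cc(OC(C)=O)ccc2c(=O)c1OC(C)=O
F2 | step 6 | trans-2-(3,4-dimethoxy-6-nitrocyclohex-3-en-1-yl)-4-oxo-4H-chromene-3,7-diyl diacetate (racemic, one enantiomer drawn) | COC1=C(OC)C[C@@H]([N+](=O)[O-])[C@H](c2oc3cc(OC(C)=O)ccc3c(=O)c2OC(C)=O)C1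
F3 | step 5 | 3,7-dihydroxy-4-oxo-4H-chromene-2-carbaldehyde | O=Cc1oc2cc(O)ccc2c(=O)c1O
F4 | step 5 | 3,7-bis(methoxymethoxy)-4-oxo-4H-chromene-2-carbaldehyde | COCOc1ccc2c(c1)oc(C=O)c(OCOC)c2=O
F5 | step 5 | 2-ethynyl-3,7-bis(methoxymethoxy)-4H-chromen-4-one | C#Cc1oc2cc(OCOC)ccc2c(=O)c1OCOC
F6 | step 5 | 2-ethynyl-3,7-dihydroxy-4H-chromen-4-one | C#Cc1oc2cc(O)ccc2c(=O)c1O
F7 | step 3 | 4-[2-(acetyloxy)-3-oxobutanoyl]-3-hydroxyphenyl acetate (racemic, readily enolised) | CC(=O)OC(C(C)=O)C(=O)c1ccc(OC(C)=O)cc1O
F8 | step 9 | 2-(3,4-dimethoxyphenyl)-7-hydroxy-4-oxo-4H-chromen-3-yl acetate | COc1ccc(-c2oc3cc(O)ccc3c(=O)c2OC(C)=O)cc1OC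
F9 | step 9 | 2-(3,4-dimethoxyphenyl)-7-[(3-methylbut-2-en-1-yl)oxy]-4-oxo-4H-chromen-3-yl acetate | COc1ccc(-c2oc3cc(OCC=C(C)C)ccc3c(=O)c2OC(C)=O)cc1OC
F10 | step 2 | 4-(bromoacetyl)-1,3-phenylene diacetate | CC(=O)Oc1ccc(C(=O)CBr)c(OC(C)=O)c1
A1 | alternative 1 | 7-(benzyloxy)-5-chloro-2-(3,4-dimethoxyphenyl)-4H-chromen-4-one | COc1ccc(-c2cc(=O)c3c(Cl)cc(OCc4ccccc4)cc3o2)cc1OC
A2 | alternative 1 | 3-(3,4-dimethoxyphenyl)prop-2-ynoic acid | COc1ccc(C#CC(=O)O)cc1OC
A3 | alternative 1 | 5-(benzyloxy)-3-chloro-2-(trimethylsilyl)phenyl trifluoromethanesulfonate | C[Si](C)(C)c1c(Cl)cc(OCc2ccccc2)cc1OS(=O)(=O)C(F)(F)F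
A4 | alternative 2 | 2-(3,4-dimethoxyphenyl)-3,7-dihydroxy-4H-chromen-4-one (identical with 11) | COc1ccc(-c2oc3cc(O)ccc3c(=O)c2O)cc1OC
A5 | alternative 2 | (Z)-2-(3,4-dimethoxybenzylidene)-6-hydroxy-1-benzofuran-3(2H)-one | COc1ccc(/C=C2\Oc3cc(O)ccc3C2=O)cc1OC
A6 | alternative 2 | 2-bromo-2-[bromo(3,4-dimethoxyphenyl)methyl]-6-hydroxy-1-benzofuran-3(2H)-one (mixture of stereoisomers) | COc1ccc(C(Br)C2(Br)Oc3cc(O)ccc3C2=O)cc1OC
A7 | alternative 3 | trans-2-(3,4-dimethoxyphenyl)-3-hydroxy-7-[(3-methylbut-2-en-1-yl)oxy]-2,3-dihydro-4H-chromen-4-one (racemic, one enantiomer drawn) | COc1ccc([C@@H]2Oc3cc(OCC=C(C)C)ccc3C(=O)[C@H]2O)cc1OC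
A8 | alternative 3 | 2-[1-(3,4-dimethoxyphenyl)-2-oxoethoxy]-4-[(3-methylbut-2-en-1-yl)oxy]benzaldehyde (racemic) | COc1ccc(C(C=O)Oc2cc(OCC=C(C)C)ccc2C=O)cc1OC
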